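**Retrosynthetic overview**
1. Target 13 comes from its MOM ether 12 by acetal cleavage. In 12 both pyran rings are cut at once, each at its C3–C4 bond and its O1–C2 bond (chromene numbering), giving biphenyl bis-salicylaldehyde 8 and two molecules of 2-methylprop-1-enylboronic acid 9.
2. Enabling feature: in each chromene the atoms O1–C8a=C4a–C4=C3–C2 form a 1-oxatriene laid over the arene. Each pyran is thus the closed valence isomer of an ortho-quinone methide whose methide carbon C4 is a salicylaldehyde carbon ortho to O1, and whose C2 carries the gem-dimethyl group.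
3. 8 comes from a Suzuki–Miyaura coupling (C6–C6' biaryl bond) of bromide 4 and boronate 7.
4. 4 comes from 4-bromophenol 1 by ortho-C-prenylation and ortho-formylation; 7 comes from catechol aldehyde 5 by regioselective MOM protection and borylation.
5. Ring order: both benzene rings are bought; the two pyran rings are formed last and together in one flask.

Key step: step 6

Assumption: 5-bromo-2,3-dihydroxybenzaldehyde 5 and boronic acid 9 are taken as catalogue chemicals; the target is achiral, so no stereocentre has to be set.

**Step 1**
Reactants: 1 4-bromophenol; 2 prenyl bromide (1-bromo-3-methylbut-2-ene)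
Product: 3 4-bromo-2-(3-methylbut-2-en-1-yl)phenol
Conditions: NaH (1.1 equiv), toluene, 0 °C; then 2 (1.0 equiv), 0 °C to rt
Reagents that add atoms: none
Why: Ortho-selective C-alkylation of a sodium phenoxide (phenoxide C-prenylation): in toluene the tight Na–O ion pair shields oxygen and steers the allylic bromide to the ortho carbon, the para carbon being blocked by bromine, and the dienone formed rearomatises to the phenol.

**Step 2**
Reactants: 3 4-bromo-2-(3-methylbut-2-en-1-yl)phenol
Product: 4 5-bromo-2-hydroxy-3-(3-methylbut-2-en-1-yl)benzaldehyde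
Conditions: MgCl2 (2 equiv), Et3N (4 equiv), (CH2O)n (6 equiv), MeCN, 80 °C; cold aq. citric acid work-up
Reagents that add atoms: paraformaldehyde (as formaldehyde), C=O
Why: Casnati–Skattebøl ortho-formylation: the magnesium phenoxide delivers formaldehyde to the only free ortho carbon and a second formaldehyde oxidises the benzylic alkoxide by hydride transfer, under non-acidic conditions that leave the prenyl alkene alone.

**Step 3**
Reactants: 5 5-bromo-2,3-dihydroxybenzaldehyde
Product: 6 5-bromo-2-hydroxy-3-(methoxymethoxy)benzaldehyde
Conditions: NaH (2.2 equiv), DMF/THF, 0 °C; then MOMCl (1.0 equiv), 0 °C to rt; aq. NH4Cl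
Reagents that add atoms: chloromethyl methyl ether (MOMCl), COCCl
Why: Williamson-type O-alkylation of the catechol dianion: the C2 phenoxide is conjugated with and chelated to the formyl group, so the more basic C3 phenoxide should take the single equivalent of MOMCl.

**Step 4**
Reactants: 6 5-bromo-2-hydroxy-3-(methoxymethoxy)benzaldehyde
Product: 7 2-hydroxy-3-(methoxymethoxy)-5-(4,4,5,5-tetramethyl-1,3,2-dioxaborolan-2-yl)benzaldehyde
Conditions: B2pin2 (1.2 equiv), Pd(dppf)Cl2 (5 mol %), KOAc (3 equiv), 1,4-dioxane, 90 °C, Ar
Reagents that add atoms: bis(pinacolato)diboron, CC1(C)OB(OC1(C)C)B1OC(C)(C)C(C)(C)O1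
Why: Miyaura borylation: oxidative addition of zerovalent palladium into the C–Br bond and acetate-assisted transmetalation with B2pin2 tolerate the free phenol, the aldehyde and the MOM acetal.

**Step 5**
Reactants: 4 5-bromo-2-hydroxy-3-(3-methylbut-2-en-1-yl)benzaldehyde; 7 2-hydroxy-3-(methoxymethoxy)-5-(4,4,5,5-tetramethyl-1,3,2-dioxaborolan-2-yl)benzaldehyde
Product: 8 4,4'-dihydroxy-5-(methoxymethoxy)-5'-(3-methylbut-2-en-1-yl)-[1,1'-biphenyl]-3,3'-dicarbaldehyde
Conditions: Pd(PPh3)4 (5 mol %), K2CO3 (4 equiv), 1,4-dioxane/H2O (4:1), 85 °C, Ar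
Reagents that add atoms: none
Why: Suzuki–Miyaura cross-coupling forms the biaryl bond; 5-bromo- and 5-boryl-salicylaldehydes are routine partners as their phenoxides, and the prenyl group and MOM ether are inert to aqueous carbonate.

**Step 6**
Reactants: 8 4,4'-dihydroxy-5-(methoxymethoxy)-5'-(3-methylbut-2-en-1-yl)-[1,1'-biphenyl]-3,3'-dicarbaldehyde; 9 2-methylprop-1-en-1-ylboronic acid (two molecules are consumed)
Product: 12 8-(methoxymethoxy)-2,2,2',2'-tetramethyl-8'-(3-methylbut-2-en-1-yl)-2H,2'H-6,6'-bichromene, via bis-Petasis amine adduct 10 (not isolated), via bis-ortho-quinone methide 11 (not isolated)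
Conditions: 9 (3 equiv), Bn2NH (2.2 equiv), 1,4-dioxane, 50 °C then 95 °C, Ar
Reagents that add atoms: none
Why: Each formyl group condenses with dibenzylamine to an iminium ion ortho to a phenol; the phenoxide binds 9 as a tetracoordinate boronate and hands the 2-methylprop-1-enyl group, through its boron-bearing carbon, to the iminium carbon (the C3–C4 bond of each chromene, Petasis borono-Mannich reaction) to give 10, and at 95 °C each aminophenol loses dibenzylamine to the ortho-quinone methide stage 11, whose O1=C8a–C4a=C4–C3=C2 oxatriene closes to the pyran (the O1–C2 bond of each chromene). The closest known reaction type is the amine-mediated condensation of salicylaldehydes with alkenylboronic acids to 2H-chromenes, here run twice on one molecule. Each of the two pyran rings closes by a thermal disrotatory oxa-6π electrocyclisation, made irreversible by the return of aromaticity and favoured by the gem-dimethyl group at C2. No stereocentre remains: the aminated benzylic carbons of 10 form as a diastereomer mixture and become sp2 on amine loss, and each C2 carries two methyl groups. The selectivity needed is alkenyl transfer to the two formyl carbons only and closure onto the correct oxygen; it is secured because boron is delivered only from a free hydroxyl ortho to an iminium carbon (the third oxygen is capped as its MOM ether, ring A has a single phenolic oxygen) and because transfer through the boron-bearing carbon places C3 next to C4 and the dimethylated carbon next to oxygen. The prenyl group, the MOM ether and the biaryl bond should be untouched by the neutral amine/boronic acid medium; 11 is drawn with both rings open in the geometry that closes, although the two rings pass through this stage independently.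

**Step 7**
Reactants: 12 8-(methoxymethoxy)-2,2,2',2'-tetramethyl-8'-(3-methylbut-2-en-1-yl)-2H,2'H-6,6'-bichromene
Product: 13 2,2,2',2'-tetramethyl-8'-(3-methylbut-2-en-1-yl)-2H,2'H-[6,6'-bichromen]-8-ol (target)
Conditions: 2 M aq. HCl, MeOH/THF, 45 °C
Reagents that add atoms: none
Why: Acid-catalysed acetal exchange (methanolysis of the MOM ether) frees the C8 hydroxyl; ring A has no free phenol beside the prenyl group, so acid-induced chroman formation is excluded, and the trisubstituted alkene and both 2,2-dimethylchromenes should tolerate dilute acid at this temperature.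

**Compound list**
1 | 4-bromophenol | Oc1ccc(Br)cc1 | starting material
2 | prenyl bromide (1-bromo-3-methylbut-2-ene) | CC(C)=CCBr | starting material
3 | 4-bromo-2-(3-methylbut-2-en-1-yl)phenol | CC(C)=CCc1cc(Br)ccc1O | intermediate
4 | 5-bromo-2-hydroxy-3-(3-methylbut-2-en-1-yl)benzaldehyde | CC(C)=CCc1cc(Br)cc(C=O)c1O | intermediate
5 | 5-bromo-2,3-dihydroxybenzaldehyde | O=Cc1cc(Br)cc(O)c1O | starting material
6 | 5-bromo-2-hydroxy-3-(methoxymethoxy)benzaldehyde | COCOc1cc(Br)cc(C=O)c1O | intermediate
7 | 2-hydroxy-3-(methoxymethoxy)-5-(4,4,5,5-tetramethyl-1,3,2-dioxaborolan-2-yl)benzaldehyde | COCOc1cc(B2OC(C)(C)C(C)(C)O2)cc(C=O)c1O | intermediate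
8 | 4,4'-dihydroxy-5-(methoxymethoxy)-5'-(3-methylbut-2-en-1-yl)-[1,1'-biphenyl]-3,3'-dicarbaldehyde | CC(C)=CCc1cc(-c2cc(C=O)c(O)c(OCOC)c2)cc(C=O)c1O | intermediate
9 | 2-methylprop-1-en-1-ylboronic acid | CC(C)=CB(O)O | starting material
10 | bis-Petasis amine adduct: biphenyl 8 with each CHO replaced by CH(NBn2)CH=CMe2 (diastereomer mixture, both stereocentres erased in the same flask) | CC(C)=CCc1cc(-c2cc(C(C=C(C)C)N(Cc3ccccc3)Cc3ccccc3)c(O)c(OCOC)c2)cc(C(C=C(C)C)N(Cc2ccccc2)Cc2ccccc2)c1O | intermediate
11 | bis-ortho-quinone methide: both rings as 6-(3-methylbut-2-enylidene)cyclohexa-2,4-dienones, isobutenyl group syn to C=O | CC(C)=CCC1=CC(C2=C/C(=C/C=C(C)C)C(=O)C(OCOC)=C2)=C/C(=C/C=C(C)C)C1=O | intermediate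
12 | 8-(methoxymethoxy)-2,2,2',2'-tetramethyl-8'-(3-methylbut-2-en-1-yl)-2H,2'H-6,6'-bichromene | CC(C)=CCc1cc(-c2cc(OCOC)c3c(c2)C=CC(C)(C)O3)cc2c1OC(C)(C)C=C2 | intermediate
13 | 2,2,2',2'-tetramethyl-8'-(3-methylbut-2-en-1-yl)-2H,2'H-[6,6'-bichromen]-8-ol | CC(C)=CCc1cc(-c2cc(O)c3c(c2)C=CC(C)(C)O3)cc2c1OC(C)(C)C=C2 | target

**Step count**
Total steps: 7. Longest linear sequence: 5 steps (steps 3, 4, 5, 6, 7; equally steps 1, 2, 5, 6, 7).

**Steps most likely to fail**

Step 6. The alkenyl transfer from the hindered, β,β-disubstituted boronic acid may be slow at one or both sites, so that protodeboronation of 9 outruns the Mannich step and mono-annulated material accumulates. Fallback, setting out from 8: addition of excess 2-methylprop-1-enylmagnesium bromide (THF, −20 °C to rt) to both formyl groups should give the bis(allylic alcohol) 1,1'-[4,4'-dihydroxy-5-(methoxymethoxy)-5'-(3-methylbut-2-en-1-yl)biphenyl-3,3'-diyl]bis(3-methylbut-2-en-1-ol) F1. Dehydrative cyclisation of each ortho-hydroxybenzylic allylic alcohol (catalytic PPTS, toluene, 60 °C, too weak an acid to protonate the prenyl alkene) passes through the same ortho-quinone methides and comes back to the route at 12.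

Step 1. O-alkylation and double C-alkylation may compete with the wanted single ortho-C-alkylation. Fallback, setting out from 1: copper-catalysed O-alkylation with 3-chloro-3-methylbut-1-yne (CuCl2 cat., DBU, MeCN, 0 °C) should give 1-bromo-4-[(2-methylbut-3-yn-2-yl)oxy]benzene F2. Semihydrogenation (H2, Pd/CaCO3 poisoned with Pb(OAc)2, quinoline, EtOAc) should give 1-bromo-4-[(2-methylbut-3-en-2-yl)oxy]benzene F3. Aromatic Claisen rearrangement (N,N-diethylaniline, 150 °C) then moves the allyl unit to the ortho carbon with inversion and comes back to the route at 3.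

Step 3. Regiocontrol may be lost in the mono-alkylation, with MOMCl going to the C2 oxygen or to both oxygens. Fallback, setting out from 5: exhaustive protection (MOMCl excess, i-Pr2NEt, CH2Cl2) should give 5-bromo-2,3-bis(methoxymethoxy)benzaldehyde F4. Selective methanolysis of the MOM group ortho to the formyl group (dilute HCl, MeOH, 0 to 20 °C; this acetal is the more labile because the carbonyl oxygen assists and the freed phenol is hydrogen-bonded) comes back to the route at 6.

**Further compounds**
F1 | step 6 | 1,1'-[4,4'-dihydroxy-5-(methoxymethoxy)-5'-(3-methylbut-2-en-1-yl)biphenyl-3,3'-diyl]bis(3-methylbut-2-en-1-ol) | CC(C)=CCc1cc(-c2cc(C(O)C=C(C)C)c(O)c(OCOC)c2)cc(C(O)C=C(C)C)c1O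
F2 | step 1 | 1-bromo-4-[(2-methylbut-3-yn-2-yl)oxy]benzene | C#CC(C)(C)Oc1ccc(Br)cc1
F3 | step 1 | 1-bromo-4-[(2-methylbut-3-en-2-yl)oxy]benzene | C=CC(C)(C)Oc1ccc(Br)cc1
F4 | step 3 | 5-bromo-2,3-bis(methoxymethoxy)benzaldehyde | COCOc1cc(Br)cc(C=O)c1OCOC
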